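**Retrosynthetic overview**
- Lehualide H ⇐ thioacetate SN2 displacement on the ω-chloride of the assembled pyranone. Sulfur comes last because an S-alkyl thioacetate would itself be an electrophile toward alkylzinc/palladium.
- Pyranone ⇐ palladium-catalysed three-component union of (10-chlorodecyl)zinc iodide, CO and a squarate-derived tertiary cyclobutenyl acetate. The ring C6–CH2 bond and the C5–C6 bond are both made at the CO carbon. The 4-acylcyclobutenone then opens (4π) and recloses (6π-oxa, O1–C2) in the same flask, so the pyranone is the only ring formed in the route and it is made from the cyclobutenone ring in step 4.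
- Enabling feature: ring atoms C2(=O)–C3(OMe)=C4(OMe)–C5(Me) are the four carbons of dimethyl squarate in disguise. C6 is a carbonyl-level carbon between ring O1 and the chain, so it can enter as CO and its ketone oxygen can capture the ketene at C2.
- Cyclobutenyl acetate ⇐ dimethyl squarate + MeLi, then Ac2O (one pot); zinc reagent ⇐ 10-chlorodecan-1-ol via the iodide.

Key step: step 4

Remark: the target has no stereocentre; the cyclobutenone intermediates are racemic and their quaternary carbon becomes the sp2 carbon C5 of the pyranone.

**Step 1**
Reactants: 1 dimethyl squarate (3,4-dimethoxycyclobut-3-ene-1,2-dione)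
Product: 3 rac-2,3-dimethoxy-1-methyl-4-oxocyclobut-2-en-1-yl acetate, via lithium alkoxide 2 (not isolated)
Conditions: MeLi (1.05 equiv), THF, −78 °C; then Ac2O (1.5 equiv), −78 → 0 °C
Reagents that add atoms: methyllithium, [Li]C; acetic anhydride, CC(=O)OC(C)=O
Why: 1,2-addition of methyllithium to one of the two equivalent squarate carbonyl groups is the standard entry to 4-hydroxycyclobutenones, and O-acylation of the tertiary lithium alkoxide in situ (nucleophilic acyl substitution) should install the allylic leaving group without acid, the new quaternary centre being racemic and destroyed in step 4.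

**Step 2**
Reactants: 4 10-chlorodecan-1-ol
Product: 5 1-chloro-10-iododecane
Conditions: I2, PPh3, imidazole, CH2Cl2, 0 °C → rt
Reagents that add atoms: iodine, II
Why: Appel-type iodination converts the primary alcohol into the iodide by SN2 attack of iodide on the alkoxyphosphonium ion and should leave the primary chloride untouched.

**Step 3**
Reactants: 5 1-chloro-10-iododecane
Product: 6 (10-chlorodecyl)zinc iodide (THF solution, titrated and used as such)
Conditions: Zn dust (activated with 1,2-dibromoethane and TMSCl), LiCl, THF, 40 °C
Reagents that add atoms: zinc, [Zn]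
Why: LiCl-promoted direct insertion of zinc into the C–I bond (organozinc formation) is chemoselective over the primary C–Cl bond, as in the well-known ω-chloroalkylzinc halides.

**Step 4**
Reactants: 3 rac-2,3-dimethoxy-1-methyl-4-oxocyclobut-2-en-1-yl acetate; 6 (10-chlorodecyl)zinc iodide; 7 carbon monoxide
Product: 10 pyranone 6-(10-chlorodecyl)-3,4-dimethoxy-5-methyl-2H-pyran-2-one, via 4-acylcyclobutenone 8 (not isolated), via acylvinylketene 9 (not isolated)
Conditions: Pd2(dba)3 (2.5 mol %), P(2-furyl)3 (10 mol %), CO (1 atm), THF/NMP, 25 °C (slow addition of 6), then 60 °C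
Reagents that add atoms: none
Why: Proposed new method: zerovalent palladium should ionise the tertiary allylic acetate of 3 to an η3-oxocyclobutenyl palladium acetate, after which transmetalation from 6 and migratory insertion of CO into the Pd–CH2 bond create the bond between the future ring C6 and the first chain methylene as an acylpalladium, and reductive elimination onto the methyl-bearing allyl terminus gives 4-acylcyclobutenone 8 (C5–C6 bond). On warming, 8 should undergo 4π-electrocyclic ring opening to acylvinylketene 9, which closes the pyranone ring by 6π-oxa-electrocyclisation, the C6 ketone oxygen bonding to the ketene carbon (O1–C2), so the four-membered carbocycle is exchanged for the six-membered heteroaromatic ring. The closest known reaction types are the palladium-catalysed carbonylative cross-coupling of 4-chlorocyclobut-2-enones with alkenyl- and arylstannanes, which gives 2-pyranones through the same acylcyclobutenone–ketene cascade, and the palladium-catalysed three-component coupling of allylic benzoates, CO and functionalised alkylzinc iodides to allyl alkyl ketones; new here are the sp3 zinc partner on a cyclobutenone and the tertiary, dialkoxy-substituted acetate. No stereocentre is created: the racemic quaternary carbon of 8 becomes sp2 C5, and the only stereochemical demand, the acyl group cis to the ketene in 9, should be met by the inward rotation preferred by a π-acceptor acyl group in cyclobutenone opening and by the reversibility of that opening. The step needs acyl transfer to the methyl-bearing and not the methoxy-bearing allyl terminus, and acylation instead of direct alkyl–allyl coupling; the first should follow from the π-donor methoxy group, which keeps its terminus enol-ether-like and leaves palladium σ-bound at the methyl-bearing carbon for inner-sphere bond formation, the second from the slow sp3–sp3 reductive elimination of alkyl(allyl)palladium under CO.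

**Step 5**
Reactants: 10 pyranone 6-(10-chlorodecyl)-3,4-dimethoxy-5-methyl-2H-pyran-2-one
Product: 11 lehualide H
Conditions: KSAc (1.5 equiv), NaI (0.2 equiv), DMF, 50 °C
Reagents that add atoms: potassium thioacetate, CC(=O)[S-].[K+]
Why: SN2 displacement of the primary chloride by the soft thioacetate anion, with in situ Finkelstein catalysis by iodide, should install the S-acetyl group without touching the fully substituted pyranone or its methyl ethers.

**Compound list**
1 | dimethyl squarate (3,4-dimethoxycyclobut-3-ene-1,2-dione) | COC1=C(OC)C(=O)C1=O | starting material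
2 | lithium 2,3-dimethoxy-1-methyl-4-oxocyclobut-2-en-1-olate (racemic, not isolated) | [Li+].[O-]C1(C)C(OC)=C(OC)C1=O | intermediate
3 | rac-2,3-dimethoxy-1-methyl-4-oxocyclobut-2-en-1-yl acetate | CC(=O)OC1(C)C(OC)=C(OC)C1=O | intermediate
4 | 10-chlorodecan-1-ol | OCCCCCCCCCCCl | starting material
5 | 1-chloro-10-iododecane | ClCCCCCCCCCCI | intermediate
6 | (10-chlorodecyl)zinc iodide | ClCCCCCCCCCC[Zn]I | intermediate
7 | carbon monoxide | [C-]#[O+] | starting material
8 | rac-4-(11-chloroundecanoyl)-2,3-dimethoxy-4-methylcyclobut-2-en-1-one (not isolated) | ClCCCCCCCCCCC(=O)C1(C)C(OC)=C(OC)C1=O | intermediate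
9 | (3E)-15-chloro-2,3-dimethoxy-4-methylpentadeca-1,3-diene-1,5-dione (acyl group cis to the ketene, not isolated) | O=C=C(OC)/C(OC)=C(C)\C(=O)CCCCCCCCCCCl | intermediate
10 | 6-(10-chlorodecyl)-3,4-dimethoxy-5-methyl-2H-pyran-2-one | COc1c(C)c(CCCCCCCCCCCl)oc(=O)c1OC | intermediate
11 | lehualide H, 6-(10-acetylsulfanyldecyl)-3,4-dimethoxy-5-methyl-2H-pyran-2-one | COc1c(C)c(CCCCCCCCCCSC(C)=O)oc(=O)c1OC | target

**Summary**
Total step count: 5. Longest linear sequence: 4 steps (steps 2, 3, 4, 5).

**Steps most likely to fail**

1. Step 4 (Proposed new method).
   - What may go wrong: acyl transfer to the methoxy-bearing allyl terminus, which after the same ring expansion would give the regioisomeric pyranone; direct alkyl–allyl coupling before CO uptake; or β-hydride loss from the methyl-substituted allyl complex.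
   - Fallback (known chemistry only), setting out from 5 and returning at 10. Magnesium insertion into 5 (Mg, THF) gives the Grignard reagent (10-chlorodecyl)magnesium iodide F1. Inverse addition of F1 to excess methyl chloroformate at −78 °C forms the same carbon–carbon bond and gives methyl 11-chloroundecanoate F2. Methyl 2-methoxy-3-oxopentanoate F3 is made by cross-Claisen acylation of methyl methoxyacetate with propanoyl chloride (LDA, THF, −78 °C). F3 is deprotonated twice (NaH, then n-BuLi, THF, 0 °C) and γ-acylated with F2 to give methyl 15-chloro-2-methoxy-4-methyl-3,5-dioxopentadecanoate F4. Lactonisation of F4 with DBU in toluene at 80 °C gives 6-(10-chlorodecyl)-4-hydroxy-3-methoxy-5-methyl-2H-pyran-2-one F5. O-Methylation of the 4-hydroxyl group (Me2SO4, K2CO3, acetone, reflux) rejoins the route at 10.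

2. Step 1.
   - What may go wrong: incomplete O-acylation of the hindered alkoxide, or ionisation of the tertiary allylic acetate with 1,3-transposition and loss of methyl acetate (collapse toward the cyclobutenedione) during quench, work-up or chromatography.
   - Fallback, setting out from 1 and returning at 10. The MeLi adduct is quenched with aqueous NH4Cl and isolated as the stable tertiary alcohol 4-hydroxy-2,3-dimethoxy-4-methylcyclobut-2-en-1-one F6. F6 is deprotonated (LiHMDS, THF, −78 °C, re-forming alkoxide 2) and phosphorylated with diethyl chlorophosphate to the allylic phosphate diethyl (2,3-dimethoxy-1-methyl-4-oxocyclobut-2-en-1-yl) phosphate F7. F7 is not purified but transferred cold into the step 4 mixture in place of 3, so the leaving group is generated and consumed without isolation; the route is rejoined at 10.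

3. Step 5.
   - What may go wrong: sluggish substitution of the primary chloride that forces higher temperature, with competing nucleophilic O-demethylation of the C4 methoxy group or nucleophilic opening of the pyranone, and deacetylation followed by disulfide formation.
   - Fallback, setting out from 3 and returning at 11. Step 4 is run with dec-9-en-1-ylzinc bromide F8 (from commercial 10-bromodec-1-ene, Zn, LiCl, THF, 50 °C) in place of 6. Through acylcyclobutenone rac-4-(undec-10-enoyl)-2,3-dimethoxy-4-methylcyclobut-2-en-1-one F9 and ketene (3E)-2,3-dimethoxy-4-methylpentadeca-1,3,14-triene-1,5-dione F10 (neither isolated), this should give the terminal alkene 6-(dec-9-en-1-yl)-3,4-dimethoxy-5-methyl-2H-pyran-2-one F11. Radical anti-Markovnikov thiol–ene addition of thioacetic acid (AcSH, AIBN, toluene, 70 °C) installs the thioacetate under neutral, non-nucleophilic conditions and rejoins the route at 11.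

**Further compounds**
F1 | step 4 | (10-chlorodecyl)magnesium iodide | ClCCCCCCCCCC[Mg]I
F2 | step 4 | methyl 11-chloroundecanoate | COC(=O)CCCCCCCCCCCl
F3 | step 4 | methyl 2-methoxy-3-oxopentanoate (racemic) | CCC(=O)C(OC)C(=O)OC
F4 | step 4 | methyl 15-chloro-2-methoxy-4-methyl-3,5-dioxopentadecanoate (mixture of stereoisomers) | COC(=O)C(OC)C(=O)C(C)C(=O)CCCCCCCCCCCl
F5 | step 4 | 6-(10-chlorodecyl)-4-hydroxy-3-methoxy-5-methyl-2H-pyran-2-one | COc1c(O)c(C)c(CCCCCCCCCCCl)oc1=O
F6 | step 1 | rac-4-hydroxy-2,3-dimethoxy-4-methylcyclobut-2-en-1-one | CC1(O)C(OC)=C(OC)C1=O
F7 | step 1 | rac-diethyl (2,3-dimethoxy-1-methyl-4-oxocyclobut-2-en-1-yl) phosphate | CCOP(=O)(OCC)OC1(C)C(OC)=C(OC)C1=O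
F8 | step 5 | dec-9-en-1-ylzinc bromide | C=CCCCCCCCC[Zn]Br
F9 | step 5 | rac-4-(undec-10-enoyl)-2,3-dimethoxy-4-methylcyclobut-2-en-1-one | C=CCCCCCCCCC(=O)C1(C)C(OC)=C(OC)C1=O
F10 | step 5 | (3E)-2,3-dimethoxy-4-methylpentadeca-1,3,14-triene-1,5-dione | O=C=C(OC)/C(OC)=C(C)\C(=O)CCCCCCCCC=C
F11 | step 5 | 6-(dec-9-en-1-yl)-3,4-dimethoxy-5-methyl-2H-pyran-2-one | C=CCCCCCCCCc1oc(=O)c(OC)c(OC)c1C
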